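**Retrosynthetic overview**

1. Map: 1 + 2 → 3 → 4 → (5, 6) → 7 → 8 → 9 gives the ring B aldehyde; 10 → 11 gives the ring A ketone; 9 + 11 → 12 → (13) → 14.
2. Key disconnection, C-3–C-1' of 14: back through keto acetal 13 to 2'-hydroxychalcone 12 by a 1,2-shift of the ring B aryl onto C-α, which trivalent thallium turns into an α-keto cation (enolonium) equivalent. O-1–C-2 closes and both MOM groups fall in the same pot.
3. 12 ⇒ 9 + 11 by Claisen–Schmidt condensation; the aldehyde carbon of 9 ends as C-2.
4. 9 ⇒ 8 ⇒ 7 by O-methylation and ortho-formylation at C-6, the only open ortho carbon of the 5-OH. 7 ⇒ 4 ⇒ 3 ⇒ 1 + 2: the chelated 5-OH first differentiates the two phenols and is then used to delete the C-4 carbonyl.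
5. Ring order: both benzene rings are bought (1, 10); the dimethylpyran ring on ring B is formed first (step 1); the pyranone ring C is formed last (step 8).

Assumption: 14 has no stereocentre and no configurationally stable axis, so it is achiral and the structure as drawn is its only stereoisomer; no stereocentre has to be set.

**Route**

Step 1
Reactants: 1 phloroglucinol (benzene-1,3,5-triol); 2 3-methylbut-2-enoic acid
Product: 3 5,7-dihydroxy-2,2-dimethylchroman-4-one
Conditions: P2O5, MeSO3H, 70 °C
Reagents that add atoms: none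
Why: Friedel–Crafts acylation of the threefold-symmetric triphenol followed by intramolecular oxa-Michael addition closes the dimethylpyranone ring, and the symmetry of 1 allows only one regioisomer.

Step 2
Reactants: 3 5,7-dihydroxy-2,2-dimethylchroman-4-one
Product: 4 5-hydroxy-7-(methoxymethoxy)-2,2-dimethylchroman-4-one
Conditions: MOMCl (1.1 equiv), K2CO3, acetone, 0 °C to rt
Reagents that add atoms: chloromethyl methyl ether (MOMCl), COCCl
Why: Williamson-type O-alkylation (MOM protection) goes only to the 7-OH because the 5-OH is locked in a hydrogen bond to the C-4 carbonyl and is far less acidic and nucleophilic.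

Step 3
Reactants: 4 5-hydroxy-7-(methoxymethoxy)-2,2-dimethylchroman-4-one
Product: 7 7-(methoxymethoxy)-2,2-dimethylchroman-5-ol, via aryl ethyl carbonate 5 (not isolated), via ortho-quinone methide 6 (not isolated)
Conditions: ClCO2Et, Et3N, THF, 0 °C; then NaBH4, H2O, 0 °C to rt
Reagents that add atoms: none
Why: ortho-Hydroxy-assisted deoxygenation of an aryl ketone, in which hydride reduction of the ketone of 5 triggers carbonate transfer and elimination to ortho-quinone methide 6, which NaBH4 reduces by 1,4-hydride addition, so C=O becomes CH2 and the 5-OH is freed next to a single open ortho carbon (C-6).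

Step 4
Reactants: 7 7-(methoxymethoxy)-2,2-dimethylchroman-5-ol
Product: 8 5-hydroxy-7-(methoxymethoxy)-2,2-dimethylchroman-6-carbaldehyde
Conditions: (CH2O)n, MgCl2, Et3N, MeCN, reflux
Reagents that add atoms: paraformaldehyde (reacts as formaldehyde), C=O
Why: Magnesium phenoxide-directed ortho-formylation (Casnati–Skattebøl) delivers formaldehyde through a magnesium chelate only ortho to the free OH, and since C-4a is substituted C-6 is the only possible site, which fixes the substitution pattern of ring B.

Step 5
Reactants: 8 5-hydroxy-7-(methoxymethoxy)-2,2-dimethylchroman-6-carbaldehyde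
Product: 9 5-methoxy-7-(methoxymethoxy)-2,2-dimethylchroman-6-carbaldehyde
Conditions: MeI, K2CO3, DMF, 40 °C
Reagents that add atoms: iodomethane, CI
Why: Williamson O-methylation of the chelated salicylaldehyde-type OH proceeds in a dipolar aprotic solvent and no other acidic site is present.

Step 6
Reactants: 10 1-(2,4-dihydroxyphenyl)ethan-1-one
Product: 11 1-[2-hydroxy-4-(methoxymethoxy)phenyl]ethan-1-one
Conditions: MOMCl (1.1 equiv), K2CO3, acetone, rt
Reagents that add atoms: chloromethyl methyl ether (MOMCl), COCCl
Why: Selective Williamson-type MOM protection of the 4-OH, the 2-OH being hydrogen-bonded to the acetyl carbonyl.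

Step 7
Reactants: 9 5-methoxy-7-(methoxymethoxy)-2,2-dimethylchroman-6-carbaldehyde; 11 1-[2-hydroxy-4-(methoxymethoxy)phenyl]ethan-1-one
Product: 12 (E)-1-[2-hydroxy-4-(methoxymethoxy)phenyl]-3-[5-methoxy-7-(methoxymethoxy)-2,2-dimethylchroman-6-yl]prop-2-en-1-one
Conditions: KOH, EtOH, rt, 48 h
Reagents that add atoms: none
Why: Claisen–Schmidt (crossed aldol) condensation of the enolate of 11 with the non-enolisable aldehyde 9, followed by E1cB dehydration, gives the conjugated enone with the thermodynamically favoured E geometry.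

Step 8
Reactants: 12 (E)-1-[2-hydroxy-4-(methoxymethoxy)phenyl]-3-[5-methoxy-7-(methoxymethoxy)-2,2-dimethylchroman-6-yl]prop-2-en-1-one
Product: 14 glycyrrhizaisoflavone C [7-hydroxy-3-(7-hydroxy-5-methoxy-2,2-dimethylchroman-6-yl)-4H-chromen-4-one], via β-keto dimethyl acetal 13 (not isolated)
Conditions: Tl(NO3)3·3H2O (1.1 equiv), MeOH, rt, 2 h; filter; then HCl (to 1 M), MeOH, reflux, 2 h
Reagents that add atoms: none
Why: Oxidative rearrangement of a 2'-hydroxychalcone, in which trivalent thallium binds C-α while methanol adds at C-β, so that C-α becomes an α-keto cation (enolonium) equivalent to which the very electron-rich ring B aryl migrates (forming C-3–C-1') as monovalent thallium leaves, after which acid-catalysed cyclodehydration of acetal 13 onto the 2'-OH and MOM acetal exchange give the free isoflavone.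

**Compound list**

1 | phloroglucinol (benzene-1,3,5-triol) | Oc1cc(O)cc(O)c1 | starting material
2 | 3-methylbut-2-enoic acid | CC(C)=CC(=O)O | starting material
3 | 5,7-dihydroxy-2,2-dimethylchroman-4-one | CC1(C)CC(=O)c2c(O)cc(O)cc2O1 | intermediate
4 | 5-hydroxy-7-(methoxymethoxy)-2,2-dimethylchroman-4-one | CC1(C)CC(=O)c2c(O)cc(OCOC)cc2O1 | intermediate
5 | ethyl 7-(methoxymethoxy)-2,2-dimethyl-4-oxochroman-5-yl carbonate (formed and consumed in the flask) | CCOC(=O)Oc1cc(OCOC)cc2OC(C)(C)CC(=O)c12 | intermediate
6 | 7-(methoxymethoxy)-2,2-dimethyl-2,3-dihydro-5H-chromen-5-one, the ortho-quinone methide (formed and consumed in the flask) | CC1(C)CC=C2C(=O)C=C(OCOC)C=C2O1 | intermediate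
7 | 7-(methoxymethoxy)-2,2-dimethylchroman-5-ol | CC1(C)CCc2c(O)cc(OCOC)cc2O1 | intermediate
8 | 5-hydroxy-7-(methoxymethoxy)-2,2-dimethylchroman-6-carbaldehyde | CC1(C)CCc2c(O)c(C=O)c(OCOC)cc2O1 | intermediate
9 | 5-methoxy-7-(methoxymethoxy)-2,2-dimethylchroman-6-carbaldehyde | CC1(C)CCc2c(OC)c(C=O)c(OCOC)cc2O1 | intermediate
10 | 1-(2,4-dihydroxyphenyl)ethan-1-one | CC(=O)c1ccc(O)cc1O | starting material
11 | 1-[2-hydroxy-4-(methoxymethoxy)phenyl]ethan-1-one | CC(=O)c1ccc(OCOC)cc1O | intermediate
12 | (E)-1-[2-hydroxy-4-(methoxymethoxy)phenyl]-3-[5-methoxy-7-(methoxymethoxy)-2,2-dimethylchroman-6-yl]prop-2-en-1-one | COCOc1ccc(C(=O)/C=C/c2c(OC)c3CCC(C)(C)Oc3cc2OCOC)c(O)c1 | intermediate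
13 | 1-[2-hydroxy-4-(methoxymethoxy)phenyl]-3,3-dimethoxy-2-[5-methoxy-7-(methoxymethoxy)-2,2-dimethylchroman-6-yl]propan-1-one (racemic; its stereocentre is erased in the same step; formed and consumed in the flask) | COCOc1ccc(C(=O)C(C(OC)OC)c2c(OC)c3CCC(C)(C)Oc3cc2OCOC)c(O)c1 | intermediate
14 | glycyrrhizaisoflavone C, 7-hydroxy-3-(7-hydroxy-5-methoxy-2,2-dimethylchroman-6-yl)-4H-chromen-4-one (achiral) | COc1c2c(cc(O)c1-c1coc3cc(O)ccc3c1=O)OC(C)(C)CC2 | target

**Step count**

Total: 8 steps. Longest linear sequence: 7 steps (steps 1, 2, 3, 4, 5, 7, 8 from phloroglucinol); step 6 is a one-step side branch.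

**Three steps most likely to fail, with fallbacks**

Step 8 is the riskiest. Ring B is a trioxygenated arene that trivalent thallium could oxidise, and the nitric acid released could strip a MOM group before the aryl shift. The fallback sets out from 12 and returns at 14. Chalcone 12 is first closed by oxa-Michael addition (NaOAc, EtOH, reflux) to the flavanone 7-(methoxymethoxy)-2-[5-methoxy-7-(methoxymethoxy)-2,2-dimethylchroman-6-yl]chroman-4-one F1 (racemic). Its enol ether is then attacked at C-3 by the trivalent iodine reagent PhI(OH)OTs in HC(OMe)3/MeOH; the ring B aryl shifts from C-2 to C-3 and loss of a proton gives the protected isoflavone 7-(methoxymethoxy)-3-[5-methoxy-7-(methoxymethoxy)-2,2-dimethylchroman-6-yl]-4H-chromen-4-one F2. A separate treatment with HCl in MeOH removes both MOM groups and gives 14.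

Step 7 may be slow or incomplete, because aldehyde 9 is flanked by two alkoxy groups and is electron-rich, while the enolate of 11 is deactivated by its phenoxide. The fallback sets out from 9 and 11 and returns at 12. The dianion of 11 is pre-formed with LiN(iPr)2 (2.2 equiv, THF, −78 °C) and added irreversibly to 9 to give the β-hydroxy ketone 3-hydroxy-1-[2-hydroxy-4-(methoxymethoxy)phenyl]-3-[5-methoxy-7-(methoxymethoxy)-2,2-dimethylchroman-6-yl]propan-1-one F3 (racemic). This is dehydrated separately with catalytic pyridinium p-toluenesulfonate in toluene at 60 °C to give 12.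

Step 3 may stall. The 5-OH is strongly chelated and peri-hindered, so acylation can be incomplete, and NaBH4 may cleave the carbonate before it reduces the electron-rich ketone. The fallback avoids the carbonyl stage altogether; it sets out from 1 and returns at 7. Phloroglucinol 1 is alkylated and cyclised with 2-methylbut-3-en-2-ol (BF3·OEt2, dioxane, rt) to 2,2-dimethylchroman-5,7-diol F4. The less hindered 7-OH is then protected with MOMCl (1.0 equiv, iPr2NEt, CH2Cl2, −20 °C), and the minor 5-O-MOM isomer is removed by chromatography to give 7.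

**Further compounds**

F1 | step 8 | 7-(methoxymethoxy)-2-[5-methoxy-7-(methoxymethoxy)-2,2-dimethylchroman-6-yl]chroman-4-one (racemic) | COCOc1ccc2C(=O)CC(Oc2c1)c1c(OC)c2CCC(C)(C)Oc2cc1OCOC
F2 | step 8 | 7-(methoxymethoxy)-3-[5-methoxy-7-(methoxymethoxy)-2,2-dimethylchroman-6-yl]-4H-chromen-4-one | COCOc1ccc2c(c1)occ(-c1c(OC)c3CCC(C)(C)Oc3cc1OCOC)c2=O
F3 | step 7 | 3-hydroxy-1-[2-hydroxy-4-(methoxymethoxy)phenyl]-3-[5-methoxy-7-(methoxymethoxy)-2,2-dimethylchroman-6-yl]propan-1-one (racemic) | COCOc1ccc(C(=O)CC(O)c2c(OC)c3CCC(C)(C)Oc3cc2OCOC)c(O)c1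
F4 | step 3 | 2,2-dimethylchroman-5,7-diol | CC1(C)CCc2c(O)cc(O)cc2O1
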